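## The problem

Barbatolic acid (28) is a benzyl depside. Two 3-formyl-2,4-dihydroxybenzoic acid units are joined by an ester between the ring A carboxyl group and the benzylic oxygen on C6 of ring B; ring A carries a methyl group at its own C6. The molecule has no stereocentres, so the difficulties are regiochemistry and functional-group tolerance. Each ring is pentasubstituted, with the aldehyde at C3 wedged between the C2 and C4 hydroxyl groups. Electrophilic formylation of a 2,4-dihydroxybenzoate would have to choose between C3 and C5 and needs Lewis acids that the rest of the molecule would not survive. The benzylic ester can be neither hydrogenolysed nor saponified, and the ring B carboxyl group sits ortho to the acyloxymethyl arm, so a free ortho-hydroxymethyl benzoate at any stage, or a carboxylate under forcing conditions, would close to a phthalide. The salicylaldehyde units are sensitive to base, amines and light, and 2,4-dihydroxybenzoic acids decarboxylate on heating. The enabling feature is the pattern of ring B: C5 is its only unsubstituted carbon, C2 and C4 carry oxygen and C3 a one-carbon unit. A vinylketene (C2 from the ketene carbon, C5 from the former diazo carbon, C6 and C1 from the alkene) and an oxygenated alkyne (C4 with its oxygen, C3 with its carbon substituent) deliver exactly this in a Danheiser benzannulation.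

## Retrosynthesis

**28 back to 25.** Only protecting groups are removed: the allyl ester (27 to 28), the two acetals and two MOM ethers (26 to 27) and the aryl silyl ether (25 to 26). The carboxyl group is freed last, under neutral conditions with zerovalent palladium, because the free acid beside the acyloxymethyl arm is the phthalide-prone arrangement. Benzyl-type groups are excluded by the benzylic ester, and everything else falls to fluoride or dilute acid.

**25 back to 16 and 20.** Three bonds of ring B are cut: C2–C3, C4–C5 and C1–C2. The neighbouring cut at the C3–CHO bond would bring back the C3/C5 formylation problem. Cutting the benzylic ester on an intact ring B would pass through an ortho-hydroxymethyl salicylate, which lactonizes. Here every substituent of ring B, including the masked aldehyde, is fixed by the connectivity of an acyclic diazo enone 16 and a three-carbon siloxyalkyne 20, and the depside ester is already in place before the ring becomes aromatic. The forward reaction must give a regioselective ketene–alkyne [2+2] addition and must tolerate acetals, MOM ethers and two esters. Compound 16 is planned as its E isomer (ester trans to the diazoacetyl group). A Z ester would sit beside the ketene and could close onto it to a 6-allyloxy-2-pyranone, and it would point inward in the final 6π closure.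

**16 back to 13.** The diazo group is removed, leaving methyl ketone 13. Acylation of diazomethane by an unsaturated acid chloride is the neighbouring choice, but diazomethane adds to electron-poor alkenes, and this alkene carries two carbonyl groups. Detrifluoroacetylative diazo transfer was developed for enones and asks only for kinetic enolization of the methyl group.

**13 back to 7 and 12.** The O–CH2 bond is cut, so the hindered, di-ortho-substituted acid 7 acts as an oxygen nucleophile on the allylic bromide 12, not as an acyl donor. Cutting the acyl C–O bond would need acylation by that hindered acid and a free allylic alcohol cis to an ester, which would form a butenolide.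

**12 back to 11, 9, 10 and 8.** The C–Br bond is cut with allylic transposition to the Morita–Baylis–Hillman alcohol 11. Its C–C bond between the α-carbon of methyl vinyl ketone (10) and the aldehyde carbon of allyl glyoxylate (9) is cut next; 9 comes from diallyl L-tartrate (8) by glycol cleavage. Radical bromination of a 3-methyl enoate was the alternative, but it would have to spare the allyl ester and the acetyl group.

**20 back to 17.** The O–Si bond and the alkyne C–O bond are cut, leading to commercial 3,3-diethoxyprop-1-yne (17), whose acetylide is oxidized and silylated in one flask.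

**7 back to 5, 4, 2 and 1.** The aryl–CO2H bond and then the aryl–CHO bond are cut, leading through acetal 5, aldehyde 4 and bis-MOM ether 2 to orcinol (1). Both carbons are introduced by directed ortho-metalation, so no electrophilic substitution has to choose between ring positions, and the acid is obtained without hydrolysing a hindered ester.

## Roads not taken

Alternative 1: Both salicylaldehyde units are cut at once, at the C3–CHO and C4–O bonds of each ring. In the forward step CsF in DMF would generate a C3–C4 aryne on each ring of the bis(silyl triflate) A2. DMF adds with oxygen at C4 and carbon at C3, directed by the C2 alkoxy group, and hydrolysis gives the di-MOM allyl ester A1. The merit is real: one late operation on the intact depside installs both aldehydes and both C4 phenols, and no aldehyde ever needs an acetal. On the count of steps after assembly this road is better than the chosen one. Its weak points lie before and during that step. A2 needs a contiguous silyl/triflate pair on each of two already pentasubstituted rings, so each ring has to be built as a fully regiodefined arene by sequences at least as long as those used here. Two arynes must be formed and trapped in one molecule that holds a benzylic ester and an allyl ester in hot fluoride. Any inefficiency of a single insertion counts twice. The chosen plan sets against this that each formyl carbon is placed by connectivity (ring B) or by metalation between two directing groups (ring A), in steps that can be optimized one ring at a time.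

Alternative 2: Ring A is cut at C1–C2 and C5–C6. A bis(silyloxy) ketene acetal diene A5 would add to the but-2-ynoate A4 of a finished ring B alcohol, and loss of methanol would aromatize to the orsellinate A3. The cycloaddition has reliable regiochemistry and forms the depside ester before the ring, which is as convergent as the chosen plan. Its weakness is that it spends the ring-forming step on the easy ring. The carbon skeleton of ring A can be bought as orcinol (1), whereas A4 presupposes the complete, formylated ring B, which is the actual problem. A3 still lacks the ring A aldehyde, so a Lewis acid formylation between two free hydroxyl groups, with its C3/C5 question, would have to be run in the presence of the acetal and MOM groups of ring B. The chosen plan takes four steps to acid 7 but ends them with the formyl carbon in place and regiochemically defined.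

Alternative 3: Ring B is cut at C1–C6 to a linear triketo ester A7. Mild base would fold it by aldol attack of chain C2 on the C7 ketone, and dehydration would give the resorcylate A6. This is the mildest ring formation of all: no light, no diazo compound, no silyl ynol ether, and both phenols appear free. In reagent simplicity it is better than the chosen plan. Against it stand three points. A7 is a sensitive polycarbonyl chain with other folding modes open (Claisen closure onto the ester, pyrone formation). Its C7 ketone carries an α-acyloxy group that can migrate or eliminate. Above all, A6 has hydrogen at C3, so the aldehyde would have to be introduced afterwards by electrophilic formylation between the two hydroxyl groups, with C5 as a competitor and with the acid-labile ring A protection present. The chosen plan is longer in the fragment syntheses but leaves no regiochemical decision on ring B to a reagent.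

Key step: step 11

Remark on the chemistry: diazo enone 16 is made and used as its E isomer (ester trans to the diazoacetyl group); the alkene geometry is erased on aromatization.

Abbreviation in names: ArACO = 3-(dimethoxymethyl)-2,4-bis(methoxymethoxy)-6-methylbenzoyl, the protected ring A acyl group.

## Route

Step 1
Reactants: 1 orcinol (5-methylbenzene-1,3-diol)
Product: 2 1,3-bis(methoxymethoxy)-5-methylbenzene
Conditions: NaH, MOMCl, DMF, 0 °C to rt
Reagents that add atoms: chloromethyl methyl ether, COCCl
Why: Williamson-type O-alkylation of the bis-phenoxide; MOM is stable to the organolithium and base steps that follow and is removed by dilute acid at the end.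

Step 2
Reactants: 2 1,3-bis(methoxymethoxy)-5-methylbenzene
Product: 4 2,6-bis(methoxymethoxy)-4-methylbenzaldehyde, via aryllithium 3 (not isolated)
Conditions: n-BuLi, THF, 0 °C; DMF, 0 °C to rt; aq. NH4Cl
Reagents that add atoms: N,N-dimethylformamide, CN(C)C=O
Why: Directed ortho-metalation at the position flanked by both OMOM groups (the most acidic and doubly coordinated site), then formylation with DMF; the regiochemistry is set by the two directing groups.

Step 3
Reactants: 4 2,6-bis(methoxymethoxy)-4-methylbenzaldehyde
Product: 5 2-(dimethoxymethyl)-1,3-bis(methoxymethoxy)-5-methylbenzene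
Conditions: HC(OMe)3, MeOH, PPTS (cat.), rt; Et3N quench
Reagents that add atoms: trimethyl orthoformate, COC(OC)OC; methanol, CO
Why: Acid-catalysed acetalization with the orthoformate as water scavenger; PPTS at rt is mild enough to spare aryl MOM ethers, and the acetal masks the aldehyde against organolithiums, enolates and light.

Step 4
Reactants: 5 2-(dimethoxymethyl)-1,3-bis(methoxymethoxy)-5-methylbenzene
Product: 7 3-(dimethoxymethyl)-2,4-bis(methoxymethoxy)-6-methylbenzoic acid, via aryllithium 6 (not isolated)
Conditions: s-BuLi, TMEDA, THF, −78 °C; CO2; aq. NH4Cl, 0 °C, rapid extraction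
Reagents that add atoms: carbon dioxide, O=C=O
Why: Directed ortho-metalation at the only ring hydrogen ortho to an OMOM group (the two open positions are equivalent), then carboxylation; the weakly acidic cold work-up keeps the acetal, and the acid is used at once.

Step 5
Reactants: 8 diallyl L-tartrate
Product: 9 allyl glyoxylate (allyl 2-oxoacetate)
Conditions: H5IO6, Et2O, rt
Reagents that add atoms: none
Why: Periodate glycol cleavage (Malaprade reaction) gives two molecules of the aldehyde from one diol; the allyl esters are untouched.

Step 6
Reactants: 9 allyl glyoxylate; 10 methyl vinyl ketone (but-3-en-2-one)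
Product: 11 allyl 2-hydroxy-3-methylidene-4-oxopentanoate (racemic)
Conditions: DABCO (cat.), THF, rt
Reagents that add atoms: none
Why: Morita–Baylis–Hillman reaction; glyoxylates are among the most reactive aldehyde partners, which lets the coupling outrun dimerization of the enone, and the new stereocentre is destroyed in step 7.

Step 7
Reactants: 11 allyl 2-hydroxy-3-methylidene-4-oxopentanoate
Product: 12 allyl (Z)-3-(bromomethyl)-4-oxopent-2-enoate (ester cis to CH2Br, trans to acetyl)
Conditions: PBr3, Et2O, −10 to 0 °C
Reagents that add atoms: phosphorus tribromide, BrP(Br)Br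
Why: Bromide attack on the activated alcohol with allylic transposition (SN2'), the standard conversion of Morita–Baylis–Hillman alcohols into 2-(bromomethyl)alkenyl carbonyl compounds; any α-bromo ester from direct substitution should equilibrate to the conjugated primary bromide, and the isomer with the two carbonyl groups trans is the expected thermodynamic one.

Step 8
Reactants: 7 3-(dimethoxymethyl)-2,4-bis(methoxymethoxy)-6-methylbenzoic acid; 12 allyl (Z)-3-(bromomethyl)-4-oxopent-2-enoate
Product: 13 allyl (E)-3-(ArACO-oxymethyl)-4-oxopent-2-enoate
Conditions: Cs2CO3 (0.5 equiv), DMF, 0 °C to rt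
Reagents that add atoms: none
Why: SN2 alkylation of the cesium carboxylate; a di-ortho-substituted benzoate is a poor acyl donor but an unhindered oxygen nucleophile, the allylic bromide is highly activated, and a branched SN2' ester would revert to the conjugated isomer.

Step 9
Reactants: 13 allyl (E)-3-(ArACO-oxymethyl)-4-oxopent-2-enoate
Product: 16 allyl (E)-5-diazo-3-(ArACO-oxymethyl)-4-oxopent-2-enoate, via lithium enolate 14 (not isolated), via trifluoroacetyl diketone 15 (not isolated)
Conditions: LiN(SiMe3)2, THF, −78 °C; CF3CO2CH2CF3, −78 °C; aq. NH4Cl; then 4-AcNHC6H4SO2N3, Et3N, H2O, MeCN, rt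
Reagents that add atoms: 4-acetamidobenzenesulfonyl azide, CC(=O)Nc1ccc(cc1)S(=O)(=O)N=[N+]=[N-]
Why: Detrifluoroacetylative diazo transfer: kinetic enolization of the methyl ketone, Claisen-type trifluoroacetylation, Regitz diazo transfer to the activated diketone and loss of trifluoroacetate; this is the established way to α-diazo enones and avoids diazomethane, which would add to the alkene.

Step 10
Reactants: 17 3,3-diethoxyprop-1-yne
Product: 20 3,3-diethoxy-1-(triisopropylsilyloxy)prop-1-yne, via lithium acetylide 18 (not isolated), via lithium ynolate 19 (not isolated)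
Conditions: n-BuLi, THF, −78 °C; t-BuOOLi (t-BuOOH + LiN(SiMe3)2), −78 to 0 °C; i-Pr3SiOTf, −78 °C
Reagents that add atoms: tert-butyl hydroperoxide, CC(C)(C)OO; triisopropylsilyl trifluoromethanesulfonate, CC(C)[Si](OS(=O)(=O)C(F)(F)F)(C(C)C)C(C)C
Why: Oxygen transfer from the lithium peroxide to the acetylide gives the ynolate, and the bulky silyl triflate silylates it on oxygen; this is the standard one-flask route from terminal alkynes to triisopropylsilyl ynol ethers.

Step 11
Reactants: 16 allyl (E)-5-diazo-3-(ArACO-oxymethyl)-4-oxopent-2-enoate; 20 3,3-diethoxy-1-(triisopropylsilyloxy)prop-1-yne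
Product: 25 allyl 3-(diethoxymethyl)-6-(ArACO-oxymethyl)-2-hydroxy-4-(triisopropylsilyloxy)benzoate, via vinylketene 21 (not isolated), via vinylcyclobutenone 22 (not isolated), via dienylketene 23 (not isolated), via cyclohexadienone 24 (not isolated)
Conditions: hν (medium-pressure Hg lamp, Pyrex), ClCH2CH2Cl, rt; then 80 °C
Reagents that add atoms: none
Why: Light expels N2 from 16 and the alkenyl group migrates (Wolff rearrangement) to give vinylketene 21, whose ketene carbon becomes C2 and whose former diazo carbon becomes C5. Alkyne 20 then adds across the ketene C=C bond in a [2+2] cycloaddition: its nucleophilic carbon remote from oxygen, which bears the acetal, bonds to the ketene carbon (C2–C3) and its oxygenated carbon to the ketene α-carbon (C4–C5), so the polarization of the siloxyalkyne fixes the regiochemistry of vinylcyclobutenone 22. Reversible conrotatory 4π opening of 22 gives dienylketene 23, and a thermal disrotatory 6π electrocyclization joins the ketene carbon to the ester-bearing alkene carbon (C1–C2), closing the six-membered ring B as cyclohexadienone 24, which tautomerizes to phenol 25. This is the second-generation Danheiser benzannulation of α-diazo enones with siloxyalkynes, applied here to a more highly substituted pair. No stereocentre is formed, since the sp3 carbons of 22 and 24 are transient and are erased on aromatization. The E geometry of 16 keeps the ester carbonyl away from the ketene, so no oxa-6π closure to a pyranone can compete, and puts hydrogen on the inside of the closing triene. Pyrex-filtered light is absorbed by the diazo enone and not by the ring A benzoate, MOM ethers and acetals are inert to ketenes, and the final heating drives any remaining 22 through to 25.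

Step 12
Reactants: 25 allyl 3-(diethoxymethyl)-6-(ArACO-oxymethyl)-2-hydroxy-4-(triisopropylsilyloxy)benzoate
Product: 26 allyl 3-(diethoxymethyl)-6-(ArACO-oxymethyl)-2,4-dihydroxybenzoate
Conditions: Bu4NF, AcOH, THF, 0 °C
Reagents that add atoms: none
Why: Fluoride cleavage of the aryl silyl ether, buffered so that the esters are safe; the product is used crude, and any loss of the ring B acetal is harmless because step 13 removes it.

Step 13
Reactants: 26 allyl 3-(diethoxymethyl)-6-(ArACO-oxymethyl)-2,4-dihydroxybenzoate
Product: 27 allyl 3-formyl-6-[(3-formyl-2,4-dihydroxy-6-methylbenzoyl)oxymethyl]-2,4-dihydroxybenzoate (barbatolic acid allyl ester)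
Conditions: 2 M HCl, THF, rt to 40 °C
Reagents that add atoms: water, O
Why: Acid hydrolysis of both acetals and both MOM ethers; the benzylic ester does not ionize because its benzylic carbon is para to the aldehyde and ortho to the ester, and the ring B carboxyl group is still masked.

Step 14
Reactants: 27 barbatolic acid allyl ester
Product: 28 barbatolic acid
Conditions: Pd(PPh3)4 (cat.), p-TolSO2Na, THF/MeOH, rt; cold dilute HCl work-up
Reagents that add atoms: none
Why: Tsuji–Trost deallylation by zerovalent palladium, with the allyl group passed to sulfinate, a soft nucleophile that does not condense with aldehydes; the conditions are neutral and cold, which suits the phthalide-prone free acid.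

## Compound list

1 | orcinol (5-methylbenzene-1,3-diol) | Cc1cc(O)cc(O)c1 | starting material
2 | 1,3-bis(methoxymethoxy)-5-methylbenzene | Cc1cc(OCOC)cc(OCOC)c1 | intermediate
3 | [2,6-bis(methoxymethoxy)-4-methylphenyl]lithium | [Li]c1c(OCOC)cc(C)cc1OCOC | intermediate
4 | 2,6-bis(methoxymethoxy)-4-methylbenzaldehyde | Cc1cc(OCOC)c(C=O)c(OCOC)c1 | intermediate
5 | 2-(dimethoxymethyl)-1,3-bis(methoxymethoxy)-5-methylbenzene | Cc1cc(OCOC)c(C(OC)OC)c(OCOC)c1 | intermediate
6 | [3-(dimethoxymethyl)-2,4-bis(methoxymethoxy)-6-methylphenyl]lithium | [Li]c1c(C)cc(OCOC)c(C(OC)OC)c1OCOC | intermediate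
7 | 3-(dimethoxymethyl)-2,4-bis(methoxymethoxy)-6-methylbenzoic acid | OC(=O)c1c(C)cc(OCOC)c(C(OC)OC)c1OCOC | intermediate
8 | diallyl L-tartrate (diallyl (2R,3R)-2,3-dihydroxybutanedioate) | C=CCOC(=O)[C@H](O)[C@@H](O)C(=O)OCC=C | starting material
9 | allyl glyoxylate (allyl 2-oxoacetate) | C=CCOC(=O)C=O | intermediate
10 | methyl vinyl ketone (but-3-en-2-one) | CC(=O)C=C | starting material
11 | allyl 2-hydroxy-3-methylidene-4-oxopentanoate (racemic) | C=CCOC(=O)C(O)C(=C)C(C)=O | intermediate
12 | allyl (Z)-3-(bromomethyl)-4-oxopent-2-enoate | C=CCOC(=O)/C=C(\CBr)C(C)=O | intermediate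
13 | allyl (E)-3-(ArACO-oxymethyl)-4-oxopent-2-enoate | C=CCOC(=O)/C=C(\COC(=O)c1c(C)cc(OCOC)c(C(OC)OC)c1OCOC)C(C)=O | intermediate
14 | lithium dienolate of 13 (O-lithiated at the former acetyl group) | C=CCOC(=O)/C=C(\COC(=O)c1c(C)cc(OCOC)c(C(OC)OC)c1OCOC)C(=C)O[Li] | intermediate
15 | allyl (E)-3-(ArACO-oxymethyl)-7,7,7-trifluoro-4,6-dioxohept-2-enoate | C=CCOC(=O)/C=C(\COC(=O)c1c(C)cc(OCOC)c(C(OC)OC)c1OCOC)C(=O)CC(=O)C(F)(F)F | intermediate
16 | allyl (E)-5-diazo-3-(ArACO-oxymethyl)-4-oxopent-2-enoate | C=CCOC(=O)/C=C(\COC(=O)c1c(C)cc(OCOC)c(C(OC)OC)c1OCOC)C(=O)C=[N+]=[N-] | intermediate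
17 | 3,3-diethoxyprop-1-yne | C#CC(OCC)OCC | starting material
18 | lithium 3,3-diethoxyprop-1-yn-1-ide | [Li]C#CC(OCC)OCC | intermediate
19 | lithium 3,3-diethoxyprop-1-yn-1-olate | [Li]OC#CC(OCC)OCC | intermediate
20 | 3,3-diethoxy-1-(triisopropylsilyloxy)prop-1-yne | CCOC(OCC)C#CO[Si](C(C)C)(C(C)C)C(C)C | intermediate
21 | allyl (2Z)-3-(ArACO-oxymethyl)-5-oxopenta-2,4-dienoate (vinylketene, ester trans to the ketene arm) | C=CCOC(=O)/C=C(\COC(=O)c1c(C)cc(OCOC)c(C(OC)OC)c1OCOC)C=C=O | intermediate
22 | allyl (2Z)-4-(ArACO-oxy)-3-[3-(diethoxymethyl)-4-oxo-2-(triisopropylsilyloxy)cyclobut-2-en-1-yl]but-2-enoate (racemic) | C=CCOC(=O)/C=C(\COC(=O)c1c(C)cc(OCOC)c(C(OC)OC)c1OCOC)C1C(=O)C(C(OCC)OCC)=C1O[Si](C(C)C)(C(C)C)C(C)C | intermediate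
23 | allyl 3-(ArACO-oxymethyl)-6-(diethoxymethyl)-7-oxo-5-(triisopropylsilyloxy)hepta-2,4,6-trienoate (dienylketene, ketene arm cis to the enoate arm across the central double bond) | C=CCOC(=O)/C=C(COC(=O)c1c(C)cc(OCOC)c(C(OC)OC)c1OCOC)/C=C(O[Si](C(C)C)(C(C)C)C(C)C)\C(C(OCC)OCC)=C=O | intermediate
24 | allyl 6-(ArACO-oxymethyl)-3-(diethoxymethyl)-2-oxo-4-(triisopropylsilyloxy)cyclohexa-3,5-diene-1-carboxylate (racemic) | C=CCOC(=O)C1C(=O)C(C(OCC)OCC)=C(O[Si](C(C)C)(C(C)C)C(C)C)C=C1COC(=O)c1c(C)cc(OCOC)c(C(OC)OC)c1OCOC | intermediate
25 | allyl 3-(diethoxymethyl)-6-(ArACO-oxymethyl)-2-hydroxy-4-(triisopropylsilyloxy)benzoate | C=CCOC(=O)c1c(O)c(C(OCC)OCC)c(O[Si](C(C)C)(C(C)C)C(C)C)cc1COC(=O)c1c(C)cc(OCOC)c(C(OC)OC)c1OCOC | intermediate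
26 | allyl 3-(diethoxymethyl)-6-(ArACO-oxymethyl)-2,4-dihydroxybenzoate | C=CCOC(=O)c1c(O)c(C(OCC)OCC)c(O)cc1COC(=O)c1c(C)cc(OCOC)c(C(OC)OC)c1OCOC | intermediate
27 | allyl 3-formyl-6-[(3-formyl-2,4-dihydroxy-6-methylbenzoyl)oxymethyl]-2,4-dihydroxybenzoate | C=CCOC(=O)c1c(O)c(C=O)c(O)cc1COC(=O)c1c(C)cc(O)c(C=O)c1O | intermediate
28 | barbatolic acid (3-formyl-6-[(3-formyl-2,4-dihydroxy-6-methylbenzoyl)oxymethyl]-2,4-dihydroxybenzoic acid) | Cc1cc(O)c(C=O)c(O)c1C(=O)OCc1cc(O)c(C=O)c(O)c1C(=O)O | target

## Step count and risks

Total: 14 steps. Longest linear sequence: 10 steps (1, 2, 3, 4, 8, 9, 11, 12, 13, 14, from orcinol). The bromide branch (steps 5 to 7) and the alkyne branch (step 10) join it at steps 8 and 11.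

**Step 11 (key step).** The most likely failure is slow capture of vinylketene 21 by an alkyne that the acetal makes both more hindered and less electron-rich than the alkyl-substituted ynol ethers usually used. Ketene dimerization, light-induced alkene isomerization followed by closure to a pyranone, or acylation of the product phenol by the ketene could then take over. Fallback: keep the benzannulation but deliver C3 at the alcohol oxidation level. Commercial tert-butyldimethyl(prop-2-yn-1-yloxy)silane F1 is converted as in step 10 into 3-(tert-butyldimethylsilyloxy)-1-(triisopropylsilyloxy)prop-1-yne F2. Irradiation of 16 with F2 and heating should give allyl 3-(tert-butyldimethylsilyloxymethyl)-6-(ArACO-oxymethyl)-2-hydroxy-4-(triisopropylsilyloxy)benzoate F3. HF·pyridine buffered with pyridine in THF removes the primary silyl ether to give benzylic alcohol F4. MnO2 in CH2Cl2 oxidizes it to salicylaldehyde F5. Bu4NF/AcOH then gives the 2,4-dihydroxy aldehyde F6, and 2 M HCl in THF removes the ring A groups. This fallback sets out from 16 and rejoins the route at 27.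

**Step 9.** The amide base or the enolate may add to the doubly activated alkene, or deprotonation may occur at the acyloxymethyl group (γ to the ester), so that the enone is consumed before it is trifluoroacetylated. Fallback without a strong base, setting out from 13: soft enolization with t-BuMe2SiOTf and Et3N in CH2Cl2 at −78 °C gives the silyl dienol ether F7. N-Bromosuccinimide in THF at −78 °C gives the bromomethyl ketone F8. N,N'-Ditosylhydrazine with DBU in THF at 0 °C converts the bromide into the diazo ketone, which rejoins the route at 16.

**Step 10.** Oxygen transfer to an acetylide made less nucleophilic by the acetal may be incomplete, and the moisture-sensitive ynol ether may be lost on isolation. Fallback by Kowalski homologation, which reaches the same ynolate from an ester instead of an alkyne: commercial ethyl diethoxyacetate F9 is treated with LiCHBr2 (from CH2Br2 and lithium tetramethylpiperidide) at −78 °C to give 1,1-dibromo-3,3-diethoxypropan-2-one F10 as its enolate. n-BuLi then triggers bromine–lithium exchange and rearrangement to ynolate 19, which is silylated as before to give 20.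

**Step 4.** Deprotonation at the hindered position beside the methyl group may be slow, and the base may instead attack a MOM methylene or the acetal; acetal loss during the weakly acidic isolation is a second hazard. Fallback that fixes the metalation site by halogen, setting out from 4: N-bromosuccinimide in MeCN brominates the one activated ring position to give 3-bromo-2,6-bis(methoxymethoxy)-4-methylbenzaldehyde F11. Acetalization as in step 3 gives 2-bromo-4-(dimethoxymethyl)-3,5-bis(methoxymethoxy)-1-methylbenzene F12. Bromine–lithium exchange with n-BuLi at −78 °C generates aryllithium 6, and CO2 gives 7.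

**Step 14.** The allyl group may be transferred to a phenoxide oxygen or to the electron-rich ring A instead of to the sulfinate. Once the carboxylate is free, it may displace the ring A acid at the benzylic carbon (phthalide formation) during work-up. Fallback that removes the allyl group while the phenols and aldehydes are still masked, setting out from 25: Pd(PPh3)4 and p-TolSO2Na give 3-(diethoxymethyl)-6-(ArACO-oxymethyl)-2-hydroxy-4-(triisopropylsilyloxy)benzoic acid F13. Bu4NF/AcOH gives the 2,4-dihydroxy acid F14, and brief treatment with 2 M HCl in THF at rt removes acetals and MOM ethers to arrive at 28.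

## Further compounds

F1 | step 11 | tert-butyldimethyl(prop-2-yn-1-yloxy)silane (commercial) | C#CCO[Si](C)(C)C(C)(C)C
F2 | step 11 | 3-(tert-butyldimethylsilyloxy)-1-(triisopropylsilyloxy)prop-1-yne | CC(C)[Si](OC#CCO[Si](C)(C)C(C)(C)C)(C(C)C)C(C)C
F3 | step 11 | allyl 3-(tert-butyldimethylsilyloxymethyl)-6-(ArACO-oxymethyl)-2-hydroxy-4-(triisopropylsilyloxy)benzoate | C=CCOC(=O)c1c(O)c(CO[Si](C)(C)C(C)(C)C)c(O[Si](C(C)C)(C(C)C)C(C)C)cc1COC(=O)c1c(C)cc(OCOC)c(C(OC)OC)c1OCOC
F4 | step 11 | allyl 6-(ArACO-oxymethyl)-2-hydroxy-3-(hydroxymethyl)-4-(triisopropylsilyloxy)benzoate | C=CCOC(=O)c1c(O)c(CO)c(O[Si](C(C)C)(C(C)C)C(C)C)cc1COC(=O)c1c(C)cc(OCOC)c(C(OC)OC)c1OCOC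
F5 | step 11 | allyl 6-(ArACO-oxymethyl)-3-formyl-2-hydroxy-4-(triisopropylsilyloxy)benzoate | C=CCOC(=O)c1c(O)c(C=O)c(O[Si](C(C)C)(C(C)C)C(C)C)cc1COC(=O)c1c(C)cc(OCOC)c(C(OC)OC)c1OCOC
F6 | step 11 | allyl 6-(ArACO-oxymethyl)-3-formyl-2,4-dihydroxybenzoate | C=CCOC(=O)c1c(O)c(C=O)c(O)cc1COC(=O)c1c(C)cc(OCOC)c(C(OC)OC)c1OCOC
F7 | step 9 | allyl (E)-3-(ArACO-oxymethyl)-4-(tert-butyldimethylsilyloxy)penta-2,4-dienoate | C=CCOC(=O)/C=C(\COC(=O)c1c(C)cc(OCOC)c(C(OC)OC)c1OCOC)C(=C)O[Si](C)(C)C(C)(C)C
F8 | step 9 | allyl (E)-5-bromo-3-(ArACO-oxymethyl)-4-oxopent-2-enoate | C=CCOC(=O)/C=C(\COC(=O)c1c(C)cc(OCOC)c(C(OC)OC)c1OCOC)C(=O)CBr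
F9 | step 10 | ethyl diethoxyacetate (commercial) | CCOC(=O)C(OCC)OCC
F10 | step 10 | 1,1-dibromo-3,3-diethoxypropan-2-one (formed as its lithium enolate) | CCOC(OCC)C(=O)C(Br)Br
F11 | step 4 | 3-bromo-2,6-bis(methoxymethoxy)-4-methylbenzaldehyde | Cc1cc(OCOC)c(C=O)c(OCOC)c1Br
F12 | step 4 | 2-bromo-4-(dimethoxymethyl)-3,5-bis(methoxymethoxy)-1-methylbenzene | Cc1cc(OCOC)c(C(OC)OC)c(OCOC)c1Br
F13 | step 14 | 3-(diethoxymethyl)-6-(ArACO-oxymethyl)-2-hydroxy-4-(triisopropylsilyloxy)benzoic acid | OC(=O)c1c(O)c(C(OCC)OCC)c(O[Si](C(C)C)(C(C)C)C(C)C)cc1COC(=O)c1c(C)cc(OCOC)c(C(OC)OC)c1OCOC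
F14 | step 14 | 3-(diethoxymethyl)-6-(ArACO-oxymethyl)-2,4-dihydroxybenzoic acid | OC(=O)c1c(O)c(C(OCC)OCC)c(O)cc1COC(=O)c1c(C)cc(OCOC)c(C(OC)OC)c1OCOC
A1 | alternative 1 | 2,2'-di-O-MOM barbatolic acid allyl ester | Cc1cc(O)c(C=O)c(OCOC)c1C(=O)OCc1cc(O)c(C=O)c(OCOC)c1C(=O)OCC=C
A2 | alternative 1 | bis(3-trimethylsilyl-4-triflyloxy) depside allyl ester, the twofold aryne precursor | Cc1cc(OS(=O)(=O)C(F)(F)F)c([Si](C)(C)C)c(OCOC)c1C(=O)OCc1cc(OS(=O)(=O)C(F)(F)F)c([Si](C)(C)C)c(OCOC)c1C(=O)OCC=C
A3 | alternative 2 | ring B benzylic orsellinate with free ring A hydroxyls | Cc1cc(O)cc(O)c1C(=O)OCc1cc(OCOC)c(C(OC)OC)c(OCOC)c1C(=O)OCC=C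
A4 | alternative 2 | ring B benzylic but-2-ynoate | CC#CC(=O)OCc1cc(OCOC)c(C(OC)OC)c(OCOC)c1C(=O)OCC=C
A5 | alternative 2 | 1-methoxy-1,3-bis(trimethylsilyloxy)buta-1,3-diene | COC(O[Si](C)(C)C)=CC(=C)O[Si](C)(C)C
A6 | alternative 3 | allyl 6-(ArACO-oxymethyl)-2,4-dihydroxybenzoate | C=CCOC(=O)c1c(O)cc(O)cc1COC(=O)c1c(C)cc(OCOC)c(C(OC)OC)c1OCOC
A7 | alternative 3 | allyl 8-(ArACO-oxy)-3,5,7-trioxooctanoate | C=CCOC(=O)CC(=O)CC(=O)CC(=O)COC(=O)c1c(C)cc(OCOC)c(C(OC)OC)c1OCOC
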